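**Retrosynthetic overview**
Rings A–E run from the 2,4,6-trihydroxyphenoxy end to the 3,4,5-trihydroxyphenoxy end. Four hydroxyls sit para to a diaryl ether oxygen on their own ring: C4'–OH of ring A (para to C1'–O), C3–OH of ring B (para to C6–O, the oxygen to ring C), C4–OH of ring D (para to C1–O, the oxygen to ring C) and C4–OH of ring E (para to C1–O). Each is carried as CHO, which first activates the SNAr that makes that ether and is then turned into OH.
Target ⇐ BBr3 cleavage of ten methyl ethers ⇐ tetraphenol decamethyl ether ⇐ fourfold Baeyer–Villiger oxidation of the pentaaryl tetra-aldehyde.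
Tetra-aldehyde ⇐ two SNAr couplings of 2,6-dimethoxyhydroquinone (ring C), first at its open 4-OH with the fluoro dialdehyde A–O–B–F, then at its 1-OH between the two methoxy groups with E–O–D–F.
Each fluoro dialdehyde ⇐ SNAr of a ring B or ring D fluorophenol, whose own aldehyde is held as a dioxolane so that its C–F bond is switched off, on the para-formyl aryl fluoride of ring A or ring E; acid then frees the aldehyde and switches that C–F bond on.
Fluorophenols ⇐ lithiation next to fluorine, borylation and oxidation of aryl dioxolanes; all five benzene rings are bought and no ring is formed.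

Key step: step 12

Remark: ring B is numbered C1 (O to ring A), C2 (H), C3–C5 (OH), C6 (O to ring C); ring D is numbered C1 (O to ring C), C2 (O to ring E), C3–C5 (OH), C6 (H). 3-Fluoro-2-methoxyphenol is assumed to be a catalogue compound. All hydroquinone and polyphenol intermediates are handled under argon because they autoxidise.

**Route**

Step 1
Reactants: 1 4-fluoro-2,6-dimethoxybenzaldehyde
Product: 2 2-(4-fluoro-2,6-dimethoxyphenyl)-1,3-dioxolane
Conditions: ethylene glycol, p-toluenesulfonic acid (cat.), toluene, reflux, Dean–Stark; Et3N quench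
Reagents that add atoms: ethylene glycol, OCCO
Why: Acid-catalysed acetalisation with azeotropic removal of water should give the base-stable dioxolane, which shields the carbonyl from the organolithium of step 2 and takes away the para-activation of the C–F bond.

Step 2
Reactants: 2 2-(4-fluoro-2,6-dimethoxyphenyl)-1,3-dioxolane
Product: 5 3-(1,3-dioxolan-2-yl)-6-fluoro-2,4-dimethoxyphenol, via aryllithium 3 (not isolated), via lithium aryltrimethoxyborate 4 (not isolated)
Conditions: n-BuLi, THF, –78 °C; B(OMe)3, –78 to 0 °C; 30% H2O2, aq NaOH, 0 °C to rt; NH4Cl work-up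
Reagents that add atoms: hydrogen peroxide, OO
Why: Directed ortho-metalation at one of the two equivalent ring C–H positions, each flanked by fluorine and methoxy (held at –78 °C so that LiF loss to an aryne does not set in), followed by borylation and alkaline peroxide oxidation of the C–B bond, should give the phenol with the acetal intact.

Step 3
Reactants: 5 3-(1,3-dioxolan-2-yl)-6-fluoro-2,4-dimethoxyphenol; 1 4-fluoro-2,6-dimethoxybenzaldehyde
Product: 7 4-fluoro-3-(4-formyl-3,5-dimethoxyphenoxy)-2,6-dimethoxybenzaldehyde (fragment E–O–D–F), via dioxolane-masked diaryl ether 6 (not isolated)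
Conditions: K2CO3, DMF, 100 °C (1 in slight excess); then 1 M HCl, THF, rt
Reagents that add atoms: water, O
Why: SNAr (addition–elimination through a Meisenheimer adduct) of the phenoxide of 5 on the fluoride para to the formyl group of 1 should be clean because the fluoride of 5 sits on an acetal-bearing, electron-rich ring and cannot compete, and the acid hydrolysis of the dioxolane then restores the ring D aldehyde and arms its fluoride for step 11.

Step 4
Reactants: 8 3-fluoro-2-methoxyphenol
Product: 9 4-fluoro-2-hydroxy-3-methoxybenzaldehyde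
Conditions: MgCl2, Et3N, paraformaldehyde, MeCN, reflux; 1 M HCl work-up
Reagents that add atoms: paraformaldehyde (as formaldehyde), C=O
Why: Magnesium phenoxide-directed ortho-formylation should deliver CHO only to the single free position ortho to the hydroxyl, since the other ortho carbon carries the methoxy group.

Step 5
Reactants: 9 4-fluoro-2-hydroxy-3-methoxybenzaldehyde
Product: 10 4-fluoro-2,3-dimethoxybenzaldehyde
Conditions: MeI, K2CO3, DMF, rt
Reagents that add atoms: iodomethane, CI
Why: Williamson O-methylation at room temperature should be far faster than any attack of the phenoxide on the activated fluoride, which needs heating.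

Step 6
Reactants: 10 4-fluoro-2,3-dimethoxybenzaldehyde
Product: 11 2-(4-fluoro-2,3-dimethoxyphenyl)-1,3-dioxolane
Conditions: ethylene glycol, p-toluenesulfonic acid (cat.), toluene, reflux, Dean–Stark; Et3N quench
Reagents that add atoms: ethylene glycol, OCCO
Why: Acid-catalysed acetalisation as in step 1 should mask the aldehyde for the lithiation and switch off the para C–F bond of ring B.

Step 7
Reactants: 11 2-(4-fluoro-2,3-dimethoxyphenyl)-1,3-dioxolane
Product: 14 5-(1,3-dioxolan-2-yl)-2-fluoro-3,4-dimethoxyphenol, via aryllithium 12 (not isolated), via lithium aryltrimethoxyborate 13 (not isolated)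
Conditions: s-BuLi, THF, –78 °C; B(OMe)3, –78 to 0 °C; 30% H2O2, aq NaOH, 0 °C to rt; NH4Cl work-up
Reagents that add atoms: hydrogen peroxide, OO
Why: Directed ortho-metalation should take place at C5, the only ring hydrogen ortho to fluorine and more acidic than H6 beside the weakly directing dioxolane, and borylation–oxidation then installs the hydroxyl there.

Step 8
Reactants: 14 5-(1,3-dioxolan-2-yl)-2-fluoro-3,4-dimethoxyphenol; 15 4-fluoro-3,5-dimethoxybenzaldehyde
Product: 17 4-fluoro-5-(4-formyl-2,6-dimethoxyphenoxy)-2,3-dimethoxybenzaldehyde (fragment A–O–B–F), via dioxolane-masked diaryl ether 16 (not isolated)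
Conditions: Cs2CO3, DMSO, 120 °C (15 in excess); then 1 M HCl, THF, rt
Reagents that add atoms: water, O
Why: SNAr of the phenoxide of 14 on the fluoride para to the formyl group of 15 should form the crowded A–O–B ether without self-condensation because the ring B fluoride is unactivated while its aldehyde is an acetal, and acid hydrolysis then frees the ring B aldehyde and arms its fluoride for step 10.

Step 9
Reactants: 18 2,6-dimethoxy-1,4-benzoquinone
Product: 19 2,6-dimethoxybenzene-1,4-diol
Conditions: Na2S2O4, EtOAc/H2O, rt, Ar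
Reagents that add atoms: none
Why: Dithionite reduction of a quinone to its hydroquinone is fast and clean in a two-phase system.

Step 10
Reactants: 19 2,6-dimethoxybenzene-1,4-diol; 17 4-fluoro-5-(4-formyl-2,6-dimethoxyphenoxy)-2,3-dimethoxybenzaldehyde
Product: 20 5-(4-formyl-2,6-dimethoxyphenoxy)-4-(4-hydroxy-3,5-dimethoxyphenoxy)-2,3-dimethoxybenzaldehyde
Conditions: K2CO3 (1.2 equiv), degassed DMF, 85 °C, Ar (19 in twofold excess)
Reagents that add atoms: none
Why: SNAr on the ring B fluoride para to CHO should occur through the 4-OH of 19, which is the more acidic hydroxyl and is flanked only by CH, in preference to the 1-OH buried between two methoxy groups, with excess 19 holding back twofold arylation.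

Step 11
Reactants: 20 5-(4-formyl-2,6-dimethoxyphenoxy)-4-(4-hydroxy-3,5-dimethoxyphenoxy)-2,3-dimethoxybenzaldehyde; 7 4-fluoro-3-(4-formyl-3,5-dimethoxyphenoxy)-2,6-dimethoxybenzaldehyde
Product: 21 permethylated pentaaryl tetra-aldehyde (CHO at ring A C4' and ring B C3 and ring D C4 and ring E C4)
Conditions: Cs2CO3, degassed DMSO, 110 °C, Ar
Reagents that add atoms: none
Why: SNAr of the 2,6-dimethoxyphenoxide of 20 on the only fluoride present, which lies para to the ring D formyl group and has one unsubstituted neighbour, should close the last ether link.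

Step 12
Reactants: 21 permethylated pentaaryl tetra-aldehyde
Product: 23 tetraphenol decamethyl ether (OH at ring A C4' and ring B C3 and ring D C4 and ring E C4), via tetraformate 22 (not isolated)
Conditions: mCPBA (3-chloroperbenzoic acid, 8 equiv), CH2Cl2, 0 °C to rt; aq Na2S2O3 wash; then Et3N (cat.), MeOH, rt, Ar
Reagents that add atoms: mCPBA, OOC(=O)c1cccc(Cl)c1
Why: Each formyl group adds the peracid to give a Criegee peroxyhemiacetal, from which the aryl group shifts to the neighbouring peroxide oxygen as 3-chlorobenzoate leaves, so that four aryl C–CHO bonds become aryl C–O bonds at ring A C4', ring B C3, ring D C4 and ring E C4; base-catalysed methanolysis then removes the four formyl groups. The closest known reaction type is the Baeyer–Villiger (Dakin-type) oxidation of alkoxybenzaldehydes to aryl formates and phenols. The step closes no ring and creates no stereocenter. It needs aryl migration to outrun hydride migration at all four aldehydes: every formyl-bearing ring has an aryloxy oxygen para to the carbonyl, and rings B, D and E have in addition one or two ortho methoxy groups, all of which raise the migratory aptitude of the aryl group. The new oxygens stay masked as formates while peracid is present, and the oxidant is washed out before methanolysis, so the electron-rich free phenols should not be over-oxidised to quinones.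

Step 13
Reactants: 23 tetraphenol decamethyl ether
Product: 24 target CNP0273977.0 (tetradecahydroxy pentaaryl tetraether)
Conditions: BBr3 (30 equiv), CH2Cl2, –78 °C to rt; then H2O, 0 °C, Ar
Reagents that add atoms: none
Why: Lewis acid-mediated cleavage of aryl methyl ethers (bromide attacks the methyl carbon of the boron-complexed ether) should remove all ten methyl groups, while the diaryl ether links have no sp3 carbon to attack and remain.

**Compound list**
1 | 4-fluoro-2,6-dimethoxybenzaldehyde | COc1cc(F)cc(OC)c1C=O | starting material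
2 | 2-(4-fluoro-2,6-dimethoxyphenyl)-1,3-dioxolane | COc1cc(F)cc(OC)c1C2OCCO2 | intermediate
3 | [3-(1,3-dioxolan-2-yl)-6-fluoro-2,4-dimethoxyphenyl]lithium | COc1cc(F)c([Li])c(OC)c1C2OCCO2 | intermediate
4 | lithium [3-(1,3-dioxolan-2-yl)-6-fluoro-2,4-dimethoxyphenyl]trimethoxyborate | [Li+].COc1cc(F)c([B-](OC)(OC)OC)c(OC)c1C2OCCO2 | intermediate
5 | 3-(1,3-dioxolan-2-yl)-6-fluoro-2,4-dimethoxyphenol | COc1cc(F)c(O)c(OC)c1C2OCCO2 | intermediate
6 | 4-[3-(1,3-dioxolan-2-yl)-6-fluoro-2,4-dimethoxyphenoxy]-2,6-dimethoxybenzaldehyde | COc1cc(F)c(Oc2cc(OC)c(C=O)c(OC)c2)c(OC)c1C3OCCO3 | intermediate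
7 | 4-fluoro-3-(4-formyl-3,5-dimethoxyphenoxy)-2,6-dimethoxybenzaldehyde | COc1cc(F)c(Oc2cc(OC)c(C=O)c(OC)c2)c(OC)c1C=O | intermediate
8 | 3-fluoro-2-methoxyphenol | COc1c(O)cccc1F | starting material
9 | 4-fluoro-2-hydroxy-3-methoxybenzaldehyde | COc1c(F)ccc(C=O)c1O | intermediate
10 | 4-fluoro-2,3-dimethoxybenzaldehyde | COc1c(F)ccc(C=O)c1OC | intermediate
11 | 2-(4-fluoro-2,3-dimethoxyphenyl)-1,3-dioxolane | COc1c(F)ccc(C2OCCO2)c1OC | intermediate
12 | [5-(1,3-dioxolan-2-yl)-2-fluoro-3,4-dimethoxyphenyl]lithium | COc1c(F)c([Li])cc(C2OCCO2)c1OC | intermediate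
13 | lithium [5-(1,3-dioxolan-2-yl)-2-fluoro-3,4-dimethoxyphenyl]trimethoxyborate | [Li+].COc1c(F)c([B-](OC)(OC)OC)cc(C2OCCO2)c1OC | intermediate
14 | 5-(1,3-dioxolan-2-yl)-2-fluoro-3,4-dimethoxyphenol | COc1c(F)c(O)cc(C2OCCO2)c1OC | intermediate
15 | 4-fluoro-3,5-dimethoxybenzaldehyde | COc1cc(C=O)cc(OC)c1F | starting material
16 | 4-[5-(1,3-dioxolan-2-yl)-2-fluoro-3,4-dimethoxyphenoxy]-3,5-dimethoxybenzaldehyde | COc1c(F)c(Oc2c(OC)cc(C=O)cc2OC)cc(C3OCCO3)c1OC | intermediate
17 | 4-fluoro-5-(4-formyl-2,6-dimethoxyphenoxy)-2,3-dimethoxybenzaldehyde | COc1c(F)c(Oc2c(OC)cc(C=O)cc2OC)cc(C=O)c1OC | intermediate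
18 | 2,6-dimethoxy-1,4-benzoquinone | COC1=CC(=O)C=C(OC)C1=O | starting material
19 | 2,6-dimethoxybenzene-1,4-diol | COc1cc(O)cc(OC)c1O | intermediate
20 | 5-(4-formyl-2,6-dimethoxyphenoxy)-4-(4-hydroxy-3,5-dimethoxyphenoxy)-2,3-dimethoxybenzaldehyde | COc1cc(Oc2c(OC)c(OC)c(C=O)cc2Oc3c(OC)cc(C=O)cc3OC)cc(OC)c1O | intermediate
21 | permethylated pentaaryl tetra-aldehyde; rings A–E linked as in the target, ten OMe, CHO at ring A C4', ring B C3, ring D C4, ring E C4 | O=Cc1cc(OC)c(Oc2cc(C=O)c(OC)c(OC)c2Oc2cc(OC)c(Oc3cc(OC)c(C=O)c(OC)c3Oc3cc(OC)c(C=O)c(OC)c3)c(OC)c2)c(OC)c1 | intermediate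
22 | tetraformate of 23 (OCHO in place of each CHO of 21) | O=COc1cc(OC)c(Oc2cc(OC=O)c(OC)c(OC)c2Oc2cc(OC)c(Oc3cc(OC)c(OC=O)c(OC)c3Oc3cc(OC)c(OC=O)c(OC)c3)c(OC)c2)c(OC)c1 | intermediate
23 | tetraphenol decamethyl ether; OH at ring A C4', ring B C3, ring D C4, ring E C4 | Oc1cc(OC)c(Oc2cc(O)c(OC)c(OC)c2Oc2cc(OC)c(Oc3cc(OC)c(O)c(OC)c3Oc3cc(OC)c(O)c(OC)c3)c(OC)c2)c(OC)c1 | intermediate
24 | CNP0273977.0, fully deprotected pentaaryl tetraether (no stereocenters) | Oc1cc(O)c(Oc2cc(O)c(O)c(O)c2Oc2cc(O)c(Oc3cc(O)c(O)c(O)c3Oc3cc(O)c(O)c(O)c3)c(O)c2)c(O)c1 | target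

**Step count**
Total: 13 steps. Longest linear sequence: 9 steps (steps 4, 5, 6, 7, 8, 10, 11, 12, 13, from 3-fluoro-2-methoxyphenol 8).

**Steps most likely to fail**

1. Step 12. Hydride migration may compete with aryl migration at the least activated aldehyde (ring A, no ortho oxygen), giving carboxylic acids. Conversion over four sites may also be uneven, leaving a mixture of partly oxidised products. Fallback, from 21 back to 23: the hydride is replaced by a methyl group that migrates far less readily. MeMgBr (THF, –78 to 0 °C) should give the tetrakis(1-hydroxyethyl) compound F1 (diastereomer mixture, of no consequence). Dess–Martin periodinane should give the tetra-acetyl compound F2. mCPBA in CH2Cl2 with NaHCO3 should then give the tetra-acetate F3 by Baeyer–Villiger oxidation of aryl methyl ketones, and K2CO3 in MeOH under argon should release 23.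

2. Step 8. Addition of the ortho-fluoro phenoxide to the fluoride carbon of 15, which is flanked by two methoxy groups, may be slow, so that ether exchange and decomposition at 120 °C overtake coupling. Fallback, from 11 back to 16: the polarity of the A–O–B bond is reversed. Aryllithium 12 is generated as in step 7 and quenched with I2 to give 2-(4-fluoro-5-iodo-2,3-dimethoxyphenyl)-1,3-dioxolane F4. A copper-catalysed Ullmann-type C–O coupling with commercial 4-hydroxy-3,5-dimethoxybenzaldehyde (COc1cc(C=O)cc(OC)c1O), using CuI, pyridine-2-carboxylic acid, K3PO4, DMSO at 90 °C, should give 16. The acid treatment of step 8 then leads to 17.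

3. Step 10. Site selectivity between the two hydroxyls of 19 may be lost, twofold arylation may occur, or the hydroquinone anion may autoxidise back to quinone under base. Fallback, from 17 back to 20: a ring C building block whose hindered oxygen is already blocked. Commercial 4-hydroxy-3,5-dimethoxybenzaldehyde with chloromethyl methyl ether and iPr2NEt should give 3,5-dimethoxy-4-(methoxymethoxy)benzaldehyde F5. mCPBA should give the aryl formate F6, and K2CO3 in MeOH the phenol 3,5-dimethoxy-4-(methoxymethoxy)phenol F7. SNAr of F7 with 17 (K2CO3, DMF, 90 °C) should give the MOM-protected trimer 5-(4-formyl-2,6-dimethoxyphenoxy)-4-[3,5-dimethoxy-4-(methoxymethoxy)phenoxy]-2,3-dimethoxybenzaldehyde F8. 2 M HCl in THF at 40 °C should then unmask 20.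

**Further compounds**
F1 | step 12 | tetrakis(1-hydroxyethyl) analogue of 21 (CH(OH)CH3 in place of each CHO, diastereomer mixture) | CC(O)c1cc(OC)c(Oc2cc(C(C)O)c(OC)c(OC)c2Oc2cc(OC)c(Oc3cc(OC)c(C(C)O)c(OC)c3Oc3cc(OC)c(C(C)O)c(OC)c3)c(OC)c2)c(OC)c1
F2 | step 12 | tetra-acetyl analogue of 21 (COCH3 in place of each CHO) | CC(=O)c1cc(OC)c(Oc2cc(C(C)=O)c(OC)c(OC)c2Oc2cc(OC)c(Oc3cc(OC)c(C(C)=O)c(OC)c3Oc3cc(OC)c(C(C)=O)c(OC)c3)c(OC)c2)c(OC)c1
F3 | step 12 | tetra-acetate of 23 | CC(=O)Oc1cc(OC)c(Oc2cc(OC(C)=O)c(OC)c(OC)c2Oc2cc(OC)c(Oc3cc(OC)c(OC(C)=O)c(OC)c3Oc3cc(OC)c(OC(C)=O)c(OC)c3)c(OC)c2)c(OC)c1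
F4 | step 8 | 2-(4-fluoro-5-iodo-2,3-dimethoxyphenyl)-1,3-dioxolane | COc1c(F)c(I)cc(C2OCCO2)c1OC
F5 | step 10 | 3,5-dimethoxy-4-(methoxymethoxy)benzaldehyde | COCOc1c(OC)cc(C=O)cc1OC
F6 | step 10 | 3,5-dimethoxy-4-(methoxymethoxy)phenyl formate | COCOc1c(OC)cc(OC=O)cc1OC
F7 | step 10 | 3,5-dimethoxy-4-(methoxymethoxy)phenol | COCOc1c(OC)cc(O)cc1OC
F8 | step 10 | 5-(4-formyl-2,6-dimethoxyphenoxy)-4-[3,5-dimethoxy-4-(methoxymethoxy)phenoxy]-2,3-dimethoxybenzaldehyde | COCOc1c(OC)cc(Oc2c(OC)c(OC)c(C=O)cc2Oc3c(OC)cc(C=O)cc3OC)cc1OC
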